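**Strategy.** The plan cuts the α-methylene-γ-butyrolactone away from the ten-membered ring (germacrane numbering). The lactone oxygen on C8 is allylic to the C9=C10 alkene, so C7–C8–C9=C10 is read as a ring 1,3-diene, C7=C8–C9=C10, that has taken up a C(=CH2)–CO2 unit. The key step is a palladium-catalysed [3+2] heteroannulation of the butenolide-bridged cyclodecatriene 15 with 2-bromoacrylic acid: carbopalladation at C7 and allylic C–O closure at C8 form C11–C7 and O–C8 in one operation and set C7 and C8. Triene 15, which lacks the whole second lactone, comes from a dienal by enantioselective alkynylation, iodobutenolide formation and Nozaki–Hiyama–Kishi ring closure.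

Key step: step 10

Remark on numbering: ring carbons are C1–C10; C11, C12 (carbonyl) and C13 (methylene) belong to the methylene lactone on C7/C8; C14 is the hydroxymethyl carbon on C10; C15 is the butenolide carbonyl carbon on C4.

Remark on step 6: the (R,R)-ProPhenol/Me2Zn catalyst is assumed to deliver the alkyne to the face of enal 8 that gives the 4S carbinol; if the sense is the opposite, the (S,S) ligand is used.

Step 1
Reactants: 1 triethyl phosphonoacetate; 2 2-(2-bromoethyl)-1,3-dioxolane
Product: 3 ethyl 2-(diethoxyphosphoryl)-4-(1,3-dioxolan-2-yl)butanoate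
Conditions: NaH, DMF, 0 °C; then 2, 60 °C
Reagents that add atoms: none
Why: C-alkylation of the stabilised phosphonoacetate anion by a primary bromide (SN2) should install C1–C3 with C3 masked as a dioxolane; no stereocenter is formed.

Step 2
Reactants: 3 ethyl 2-(diethoxyphosphoryl)-4-(1,3-dioxolan-2-yl)butanoate; 4 (E)-4,4-dimethoxybut-2-enal (fumaraldehyde mono(dimethyl acetal))
Product: 5 ethyl (2E,4E)-2-[2-(1,3-dioxolan-2-yl)ethyl]-6,6-dimethoxyhexa-2,4-dienoate
Conditions: NaH, THF, 0 °C to rt
Reagents that add atoms: none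
Why: Horner–Wadsworth–Emmons olefination of an enal with an α-branched phosphonate should give the 2E trisubstituted enoate (ester trans to the dienyl chain), which places C1 cis to C8 as the ring later requires.

Step 3
Reactants: 5 ethyl (2E,4E)-2-[2-(1,3-dioxolan-2-yl)ethyl]-6,6-dimethoxyhexa-2,4-dienoate
Product: 6 (2E,4E)-2-[2-(1,3-dioxolan-2-yl)ethyl]-6,6-dimethoxyhexa-2,4-dien-1-ol
Conditions: i-Bu2AlH (2.2 equiv), CH2Cl2, −78 °C
Reagents that add atoms: none
Why: Hydride reduction of the conjugated ester (1,2-reduction with i-Bu2AlH) should give the C14 allylic alcohol while both acetals and the diene geometry stay untouched.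

Step 4
Reactants: 6 (2E,4E)-2-[2-(1,3-dioxolan-2-yl)ethyl]-6,6-dimethoxyhexa-2,4-dien-1-ol
Product: 7 tert-butyl({(2E,4E)-2-[2-(1,3-dioxolan-2-yl)ethyl]-6,6-dimethoxyhexa-2,4-dien-1-yl}oxy)diphenylsilane
Conditions: TBDPSCl, imidazole, DMF, rt
Reagents that add atoms: tert-butyl(chloro)diphenylsilane (TBDPSCl), CC(C)(C)[Si](Cl)(c1ccccc1)c1ccccc1
Why: Silylation of the primary alcohol gives an acid-stable TBDPS ether that should survive both later acetal hydrolyses and keeps O14 from attacking the allylpalladium intermediate of step 10.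

Step 5
Reactants: 7 tert-butyl({(2E,4E)-2-[2-(1,3-dioxolan-2-yl)ethyl]-6,6-dimethoxyhexa-2,4-dien-1-yl}oxy)diphenylsilane
Product: 8 (2E,4E)-5-{[(tert-butyldiphenylsilyl)oxy]methyl}-7-(1,3-dioxolan-2-yl)hepta-2,4-dienal
Conditions: PPTS (cat.), acetone/H2O (20:1), 0 °C to rt
Reagents that add atoms: water, O
Why: Chemoselective acetal hydrolysis: the dienyl dimethyl acetal ionises through a pentadienyl oxocarbenium ion far faster than the saturated dioxolane, so only the C6 aldehyde should be freed.

Step 6
Reactants: 8 (2E,4E)-5-{[(tert-butyldiphenylsilyl)oxy]methyl}-7-(1,3-dioxolan-2-yl)hepta-2,4-dienal; 9 methyl propiolate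
Product: 10 methyl (4S,5E,7E)-8-{[(tert-butyldiphenylsilyl)oxy]methyl}-10-(1,3-dioxolan-2-yl)-4-hydroxydeca-5,7-dien-2-ynoate
Conditions: Me2Zn, (R,R)-ProPhenol (20 mol %), Ph3PO (40 mol %), toluene, 4 °C
Reagents that add atoms: none
Why: Catalytic enantioselective alkynylation of an unsaturated aldehyde (Trost ProPhenol dinuclear zinc alkynylation) should add the zinc acetylide of 9 to one aldehyde face under ligand control and set C6 (4S here, the centre that becomes 6R in the target).

Step 7
Reactants: 10 methyl (4S,5E,7E)-8-{[(tert-butyldiphenylsilyl)oxy]methyl}-10-(1,3-dioxolan-2-yl)-4-hydroxydeca-5,7-dien-2-ynoate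
Product: 13 (5S)-5-[(1E,3E)-4-{[(tert-butyldiphenylsilyl)oxy]methyl}-6-(1,3-dioxolan-2-yl)hexa-1,3-dien-1-yl]-3-iodofuran-2(5H)-one, via stannyl hydroxy ester 11 (not isolated), via iodo hydroxy ester 12 (not isolated)
Conditions: Bu3SnH (1.1 equiv), Pd(PPh3)4 (3 mol %), THF, 0 °C; then I2, CH2Cl2, 0 °C; then PPTS, benzene, 50 °C
Reagents that add atoms: iodine, II; tributyltin hydride, CCCC[SnH](CCCC)CCCC (its tin stays only in intermediate 11)
Why: Palladium-catalysed syn hydrostannation of the ynoate should place tin on C4 (α to the ester) and H on C5, iododestannylation replaces tin with retention, and the ester now cis to the C6 hydroxyl lactonises to the α-iodobutenolide with C6 untouched.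

Step 8
Reactants: 13 (5S)-5-[(1E,3E)-4-{[(tert-butyldiphenylsilyl)oxy]methyl}-6-(1,3-dioxolan-2-yl)hexa-1,3-dien-1-yl]-3-iodofuran-2(5H)-one
Product: 14 (4E,6E)-4-{[(tert-butyldiphenylsilyl)oxy]methyl}-7-[(2S)-4-iodo-5-oxo-2,5-dihydrofuran-2-yl]hepta-4,6-dienal
Conditions: PPTS, acetone/H2O (10:1), 55 °C
Reagents that add atoms: water, O
Why: Acid-catalysed hydrolysis (transacetalisation) of the dioxolane should free the C3 aldehyde under conditions mild enough for the TBDPS ether, the iodobutenolide and the dienylic lactone C–O bond.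

Step 9
Reactants: 14 (4E,6E)-4-{[(tert-butyldiphenylsilyl)oxy]methyl}-7-[(2S)-4-iodo-5-oxo-2,5-dihydrofuran-2-yl]hepta-4,6-dienal
Product: 15 (2S,5E,7E,9S)-5-{[(tert-butyldiphenylsilyl)oxy]methyl}-2-hydroxy-10-oxabicyclo[7.2.1]dodeca-1(12),5,7-trien-11-one (ten-membered carbocycle C1–C10 with 7E,9-diene, bridged C4 to C6 by the butenolide; OH on C3)
Conditions: CrCl2 (8 equiv), NiCl2 (5 mol %), DMSO/THF (3:1), rt, syringe-pump addition to 2 mM
Reagents that add atoms: none
Why: Nozaki–Hiyama–Kishi reaction: nickel-catalysed activation of the C4–I bond and transfer to chromium give an alkenylchromium species (trivalent chromium) that should add to the C3 aldehyde under neutral conditions at high dilution to close the ten-membered ring; C3 is set by the ring-closing transition state, which is expected to expose the aldehyde face leading to the 3S alcohol (the epimer is covered by a fallback).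

Step 10
Reactants: 15 (2S,5E,7E,9S)-5-{[(tert-butyldiphenylsilyl)oxy]methyl}-2-hydroxy-10-oxabicyclo[7.2.1]dodeca-1(12),5,7-trien-11-one; 16 2-bromoacrylic acid
Product: 17 (3S,6R,7S,8R)-14-(tert-butyldiphenylsilyloxy)-3-hydroxygermacra-4,9,11(13)-triene-15,6:12,8-diolide (the target without the isobutyryl group and with O14 silylated)
Conditions: Pd2(dba)3 (5 mol %), Ag2CO3 (1.5 equiv), DMF, 50 °C
Reagents that add atoms: none
Why: Zerovalent palladium inserts into the C–Br bond of 16, the α-carboxyvinylpalladium species adds syn across C7=C8 with carbon going to C7 (C10 is fully substituted, and only addition at C7 gives an allyl complex), and the η3-allyl over C8–C9–C10 is captured at C8 by the palladium-bound carboxylate, which forms C11–C7 and O–C8 in one operation and returns zerovalent palladium. The closest known reaction type is the Larock heteroannulation of 1,3-dienes by organic halides that carry a carboxylic acid or another oxygen nucleophile. The lactone closes in a 5-exo mode onto the allyl terminus C8, and the C9=C10 bond left outside the new ring should keep its geometry because the fully substituted C10 resists the σ-allyl formation needed for syn/anti exchange. C7 is set by the face of carbopalladation: the E-C7=C8 bond stands across the ten-membered ring, only its outer face is open, and the reactive conformer is taken to have the C6–O bond near the alkene plane with C5 on the inner face. C8 is set by delivery of oxygen from palladium on that same face, because the ring bond C7–C8 cannot rotate to allow backside attack, and syn addition to an E alkene gives the trans-fused lactone. The step needs selectivity for the diene over the trisubstituted butenolide alkene and survival of the allylic C6–O bond; phosphine-free conditions with Ag2CO3 (fast oxidative addition, bromide removal, low concentration of zerovalent palladium) are chosen to secure both.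

Step 11
Reactants: 17 (3S,6R,7S,8R)-14-(tert-butyldiphenylsilyloxy)-3-hydroxygermacra-4,9,11(13)-triene-15,6:12,8-diolide
Product: 18 (3S,6R,7S,8R)-14-(tert-butyldiphenylsilyloxy)-3-(2-methylpropanoyloxy)germacra-4,9,11(13)-triene-15,6:12,8-diolide
Conditions: (i-PrCO)2O, Et3N, DMAP (cat.), CH2Cl2, 0 °C to rt
Reagents that add atoms: 2-methylpropanoic anhydride (isobutyric anhydride), CC(C)C(=O)OC(=O)C(C)C
Why: DMAP-catalysed acyl transfer to the secondary C3 alcohol should proceed with retention at C3 and leave both lactones and the silyl ether intact.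

Step 12
Reactants: 18 (3S,6R,7S,8R)-14-(tert-butyldiphenylsilyloxy)-3-(2-methylpropanoyloxy)germacra-4,9,11(13)-triene-15,6:12,8-diolide
Product: 19 (3S,6R,7S,8R)-14-hydroxy-3-(2-methylpropanoyloxy)germacra-4,9,11(13)-triene-15,6:12,8-diolide (CNP0322767.4)
Conditions: HF·pyridine, THF/pyridine, 0 °C to rt
Reagents that add atoms: none
Why: Fluoride-mediated cleavage of the Si–O bond under buffered, weakly acidic conditions should free the C14 alcohol without touching the ester, the lactones or the conjugate acceptors.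

**Compound list**

1 | triethyl phosphonoacetate | CCOC(=O)CP(=O)(OCC)OCC | starting material
2 | 2-(2-bromoethyl)-1,3-dioxolane | BrCCC1OCCO1 | starting material
3 | ethyl 2-(diethoxyphosphoryl)-4-(1,3-dioxolan-2-yl)butanoate | CCOC(=O)C(CCC1OCCO1)P(=O)(OCC)OCC | intermediate
4 | (E)-4,4-dimethoxybut-2-enal | COC(OC)/C=C/C=O | starting material
5 | ethyl (2E,4E)-2-[2-(1,3-dioxolan-2-yl)ethyl]-6,6-dimethoxyhexa-2,4-dienoate | COC(OC)/C=C/C=C(/C(=O)OCC)CCC1OCCO1 | intermediate
6 | (2E,4E)-2-[2-(1,3-dioxolan-2-yl)ethyl]-6,6-dimethoxyhexa-2,4-dien-1-ol | COC(OC)/C=C/C=C(/CO)CCC1OCCO1 | intermediate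
7 | tert-butyl({(2E,4E)-2-[2-(1,3-dioxolan-2-yl)ethyl]-6,6-dimethoxyhexa-2,4-dien-1-yl}oxy)diphenylsilane | COC(OC)/C=C/C=C(/CO[Si](c1ccccc1)(c1ccccc1)C(C)(C)C)CCC1OCCO1 | intermediate
8 | (2E,4E)-5-{[(tert-butyldiphenylsilyl)oxy]methyl}-7-(1,3-dioxolan-2-yl)hepta-2,4-dienal | O=C/C=C/C=C(/CO[Si](c1ccccc1)(c1ccccc1)C(C)(C)C)CCC1OCCO1 | intermediate
9 | methyl propiolate | C#CC(=O)OC | starting material
10 | methyl (4S,5E,7E)-8-{[(tert-butyldiphenylsilyl)oxy]methyl}-10-(1,3-dioxolan-2-yl)-4-hydroxydeca-5,7-dien-2-ynoate | COC(=O)C#C[C@@H](O)/C=C/C=C(/CO[Si](c1ccccc1)(c1ccccc1)C(C)(C)C)CCC1OCCO1 | intermediate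
11 | methyl (2E,4S,5E,7E)-8-{[(tert-butyldiphenylsilyl)oxy]methyl}-10-(1,3-dioxolan-2-yl)-4-hydroxy-2-(tributylstannyl)deca-2,5,7-trienoate | COC(=O)/C(=C\[C@@H](O)/C=C/C=C(/CO[Si](c1ccccc1)(c1ccccc1)C(C)(C)C)CCC1OCCO1)[Sn](CCCC)(CCCC)CCCC | intermediate (not isolated)
12 | methyl (2E,4S,5E,7E)-8-{[(tert-butyldiphenylsilyl)oxy]methyl}-10-(1,3-dioxolan-2-yl)-4-hydroxy-2-iododeca-2,5,7-trienoate | COC(=O)/C(I)=C\[C@@H](O)/C=C/C=C(/CO[Si](c1ccccc1)(c1ccccc1)C(C)(C)C)CCC1OCCO1 | intermediate (not isolated)
13 | (5S)-5-[(1E,3E)-4-{[(tert-butyldiphenylsilyl)oxy]methyl}-6-(1,3-dioxolan-2-yl)hexa-1,3-dien-1-yl]-3-iodofuran-2(5H)-one | O=C1O[C@@H](/C=C/C=C(/CO[Si](c2ccccc2)(c2ccccc2)C(C)(C)C)CCC2OCCO2)C=C1I | intermediate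
14 | (4E,6E)-4-{[(tert-butyldiphenylsilyl)oxy]methyl}-7-[(2S)-4-iodo-5-oxo-2,5-dihydrofuran-2-yl]hepta-4,6-dienal | O=C1O[C@@H](/C=C/C=C(/CO[Si](c2ccccc2)(c2ccccc2)C(C)(C)C)CCC=O)C=C1I | intermediate
15 | (2S,5E,7E,9S)-5-{[(tert-butyldiphenylsilyl)oxy]methyl}-2-hydroxy-10-oxabicyclo[7.2.1]dodeca-1(12),5,7-trien-11-one | O=C1O[C@@H]2C=C1[C@@H](O)CC/C(CO[Si](c3ccccc3)(c3ccccc3)C(C)(C)C)=C\C=C\2 | intermediate
16 | 2-bromoacrylic acid | C=C(Br)C(=O)O | starting material
17 | (3S,6R,7S,8R)-14-(tert-butyldiphenylsilyloxy)-3-hydroxygermacra-4,9,11(13)-triene-15,6:12,8-diolide | C=C1C(=O)O[C@@H]2/C=C(/CO[Si](c4ccccc4)(c4ccccc4)C(C)(C)C)CC[C@H](O)C3=C[C@@H](OC3=O)[C@@H]12 | intermediate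
18 | (3S,6R,7S,8R)-14-(tert-butyldiphenylsilyloxy)-3-(2-methylpropanoyloxy)germacra-4,9,11(13)-triene-15,6:12,8-diolide | C=C1C(=O)O[C@@H]2/C=C(/CO[Si](c4ccccc4)(c4ccccc4)C(C)(C)C)CC[C@H](OC(=O)C(C)C)C3=C[C@@H](OC3=O)[C@@H]12 | intermediate
19 | (3S,6R,7S,8R)-14-hydroxy-3-(2-methylpropanoyloxy)germacra-4,9,11(13)-triene-15,6:12,8-diolide (CNP0322767.4) | C=C1C(=O)O[C@@H]2/C=C(/CO)CC[C@H](OC(=O)C(C)C)C3=C[C@@H](OC3=O)[C@@H]12 | target

**Step count.** Total: 12 steps. Longest linear sequence: 12 steps (1 to 19).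

**Steps most likely to fail**

Step 10 (key step). Carbopalladation of the hindered, twisted ring diene may be slow, so that the vinylpalladium species decomposes, attack may occur on the wrong face of C7=C8, or zerovalent palladium may ionise the allylic C6–O bond. The fallback keeps the same two bond formations but moves to a radical-polar crossover followed by decarboxylative methylenation. It sets out from 15: Mn(OAc)3·2H2O and potassium 3-tert-butoxy-3-oxopropanoate (KO2CCH2CO2t-Bu) in AcOH at 60 °C should add the malonyl radical to C7, oxidise the resulting allyl radical and close the carboxylate on C8 to give the α-(tert-butoxycarbonyl) lactone F1. CF3CO2H in CH2Cl2 would then give the α-carboxy lactone F2. Aqueous CH2O and Et2NH, then NaOAc/AcOH at 90 °C (decarboxylative Mannich methylenation), would install the exocyclic methylene and rejoin the route at 17.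

Step 9. The alkenylchromium species may add to the other face of the C3 aldehyde, giving mainly the 3R alcohol. The fallback sets the C3 ester by inversion instead of retention. From 14, the ring closure would give the 3R macrocyclic alcohol F3, which is taken through the conditions of step 10 to the 3R lactone F4. Mitsunobu esterification of F4 (PPh3, DIAD, 2-methylpropanoic acid, THF, 0 °C) should invert C3 and give the 3S ester directly, rejoining the route at 18.

Step 6. Face selection by the zinc catalyst may be poor on this dienal, or methyl transfer from Me2Zn may compete with alkynyl transfer. The fallback sets C6 by asymmetric reduction instead of asymmetric addition. From 8, the lithium acetylide of 9 (LiN(SiMe3)2, THF, −78 °C) would give the racemic carbinol F5, and MnO2 in CH2Cl2 would oxidise it to the ynone F6. Noyori transfer hydrogenation of the alkynyl ketone with RuCl[(S,S)-TsDPEN](p-cymene) and HCO2H/Et3N (catalyst antipode chosen for the 4S alcohol) would rejoin the route at 10.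

**Further compounds**

F1 | step 10 | tert-butyl ester of the 11-carboxy-11,13-dihydro-13-nor analogue of 17 (H and CO2t-Bu on C11 in place of the methylene, mixture at C11) | CC(C)(C)OC(=O)C1C(=O)O[C@@H]2/C=C(/CO[Si](c4ccccc4)(c4ccccc4)C(C)(C)C)CC[C@H](O)C3=C[C@@H](OC3=O)[C@@H]12
F2 | step 10 | 11-carboxy-11,13-dihydro-13-nor analogue of 17 (H and CO2H on C11, mixture at C11) | OC(=O)C1C(=O)O[C@@H]2/C=C(/CO[Si](c4ccccc4)(c4ccccc4)C(C)(C)C)CC[C@H](O)C3=C[C@@H](OC3=O)[C@@H]12
F3 | step 9 | (2R,5E,7E,9S)-5-{[(tert-butyldiphenylsilyl)oxy]methyl}-2-hydroxy-10-oxabicyclo[7.2.1]dodeca-1(12),5,7-trien-11-one (C3 epimer of 15) | O=C1O[C@@H]2C=C1[C@H](O)CC/C(CO[Si](c3ccccc3)(c3ccccc3)C(C)(C)C)=C\C=C\2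
F4 | step 9 | (3R,6R,7S,8R)-14-(tert-butyldiphenylsilyloxy)-3-hydroxygermacra-4,9,11(13)-triene-15,6:12,8-diolide (C3 epimer of 17) | C=C1C(=O)O[C@@H]2/C=C(/CO[Si](c4ccccc4)(c4ccccc4)C(C)(C)C)CC[C@@H](O)C3=C[C@@H](OC3=O)[C@@H]12
F5 | step 6 | methyl (5E,7E)-8-{[(tert-butyldiphenylsilyl)oxy]methyl}-10-(1,3-dioxolan-2-yl)-4-hydroxydeca-5,7-dien-2-ynoate (racemate) | COC(=O)C#CC(O)/C=C/C=C(/CO[Si](c1ccccc1)(c1ccccc1)C(C)(C)C)CCC1OCCO1
F6 | step 6 | methyl (5E,7E)-8-{[(tert-butyldiphenylsilyl)oxy]methyl}-10-(1,3-dioxolan-2-yl)-4-oxodeca-5,7-dien-2-ynoate | COC(=O)C#CC(=O)/C=C/C=C(/CO[Si](c1ccccc1)(c1ccccc1)C(C)(C)C)CCC1OCCO1
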